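## Structural features

Caraganin C is a 2,3,4-trisubstituted chroman: benzo ring A, with a methoxy group at C7, is fused through C4a and C8a to a dihydropyran ring made of O1, C2, C3 and C4. C2 bears a 2,4-dimethoxyphenyl ring, C3 a 4-hydroxybenzyl group and C4 an (E)-4-hydroxystyryl group. The three stereocenters C2, C3 and C4 are contiguous and all R; each neighbouring pair is trans (C2/C4 cis), so all three substituents can sit equatorial on the half-chair, which is the thermodynamically preferred arrangement. The fragile parts are the C2–O1 bond (a benzylic aryl ether of a very electron-rich arene, which ionises in acid and is cut by hydrogenolysis), the styryl double bond (no catalytic hydrogenation; sensitive to acid and oxidants) and the two free phenols. The real difficulty is to set three adjacent carbon stereocenters in the absolute sense although none carries a functional group; C4 is a doubly benzylic/allylic methine without a heteroatom handle. The key step uses the hydrogen on C2, which is α to O1, benzylic to the dimethoxyphenyl ring and 1,5 to C4. If the CH2 on C3 is written as a ketone, C4 becomes the β-carbon of an enone, C2–H a hydride donor aimed at it, and C3 the enolate carbon that closes onto C2. Both 4-hydroxyphenyl units can come from one aldehyde.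

## Logic of the disconnections

**16 ⇒ 14.** The C–H bond of the benzylic methylene on C3 and the two phenolic O–H bonds are cut, leading to 14 with an acetoxy group on that carbon and both phenols silylated. Fluoride then frees both phenols and turns the ring para to the acetoxy carbon into 15, which accepts hydride. Deoxygenation and deprotection become one basic operation, so the acid-labile C2–O1 bond never meets an acid in the presence of a hydride source. The demand is that hydride traps 15 faster than 15 tautomerises.

**14 ⇒ 13 ⇒ 12.** The acetate C–O bond and then the carbinol C–H bond are cut, returning this carbon to the ketone level of 12. The ketone is what activates the key step. The forward steps must reduce a hindered β-aryloxy ketone without base-induced loss of O1 from C2, and acylate 13 without ionising it.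

**12 ⇒ 10.** The C2–C3 bond and the C4–H bond are cut. The pyran ring and all three stereocenters disappear; 10 is an acyclic, achiral dienone in which O1 is a benzyl ether oxygen and the ether CH2 is the future C2. The forward step needs a hydridic donor C–H (supplied by the dimethoxyphenyl group), a single enone geometry and a catalyst that controls the face of hydride transfer.

**10 ⇒ 4 + 9.** The bond between ring A and the dienone β-carbon (C4a–C4) and the adjacent Cα–H bond are cut. This joins two fragments of similar size, and syn-hydroarylation of the alkyne fixes the enone geometry, which shorter condensation routes would not. The aryl group must go to the alkyne carbon remote from the carbonyl, without isomerisation and despite the ortho-alkoxy group.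

**9 ⇒ 8 ⇒ 6 + 7.** The ketone is taken back to the carbinol so that no base-sensitive terminal ynone has to be coupled; then the sp–sp2 bond between the alkyne and the styryl carbon is cut. The coupling must retain the E geometry and the oxidation must be mild.

**6 ⇒ 5 and 7 ⇒ 5.** The C=C bond of the iodoalkene and the C–C bond to the ethynyl group are cut; both halves are one-carbon and two-carbon extensions of the same aldehyde. The olefination must be E-selective.

**4 ⇒ 3 ⇒ 1 + 2.** The C–B bond and then the O–CH2 ether bond are cut. Boron allows mild transmetalation, and the ether is made directly from alcohol 2, avoiding its unstable chloride. O-alkylation must beat C-alkylation and the borylation must tolerate an electron-rich, ortho-substituted bromide.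

## Other disconnections considered

**Alternative 1:** oxa-Povarov annulation.
- **Cut:** C2–C3 and C4–C4a. The pyran ring is split into the two-carbon unit C3–C4 of diene A3, (1E,3E)-1,5-bis(4-acetoxyphenyl)penta-1,3-diene, and the O1=C2 heterodiene unit from the diaryl acetal A2.
- **Forward step:** an acid ionises A2 to an aryloxycarbenium ion. C2 adds to the diene terminus that bears the benzyl group, and ring A closes para to its methoxy group onto the internal carbon of the allyl cation. This gives caraganin C diacetate A1; deacetylation gives the target.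
- **In favour:** cationic [4+2] annulation of aryloxycarbenium ions with alkenes is a known reaction type. The carbon skeleton arrives at its final oxidation level. The E-alkene should translate into C3/C4 trans, and acid-mediated equilibration at C2 should favour all-trans.
- **Against:** the step is intermolecular, so the choice of diene terminus, ring A position and six- versus eight-membered closure rests on electronic bias alone. The skipped diene A3 may isomerise or oligomerise in acid. The dimethoxyphenyl group makes the cation weakly electrophilic. Absolute control would need a chiral counter-anion with only ion pairing to hold on to.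
- **Comparison:** this alternative is the better one on step count, redox economy and precedent for the racemic reaction. It is equal on the thermodynamic all-trans argument. It is weaker on regiochemical certainty and absolute stereocontrol, because the chosen plan ties donor, acceptor and nucleophile into one molecule and offers the catalyst a carbonyl next to C4.

**Alternative 2:** enzymatic oxygen insertion.
- **Cut:** O1–C2 and O1–C8a. O1 is removed and the ring contracts to the trans-indanone A5.
- **Forward step:** a Baeyer–Villiger monooxygenase inserts oxygen with aryl migration to give lactone A4. C2 must then be arylated and the resulting lactol reduced.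
- **In favour:** aqueous, ambient conditions and free phenols. An enzyme would leave the styryl alkene and electron-rich rings alone, where a peracid would not. The C3/C4 trans relationship is fixed beforehand and retained in the migration. The enzyme could also resolve racemic A5.
- **Against:** the key step forms no C–C bond and no stereocenter. Aryl versus alkyl migration depends on the enzyme, and a bulky 2,3-disubstituted indanone probably needs an engineered one. A5 must be made enantioenriched, or half is lost. After A4, two or three more steps install C2 with phenol protection, and the lactol reduction passes through the same benzylic cation that opens the ring; C2 is set last by substrate control.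
- **Comparison:** this alternative is better on chemoselectivity and mildness of the key step. It is at best equal on enantiocontrol. It is worse on step economy and on how the fragile C2–O1 region is made.

**Alternative 3:** phenol–dienone Friedel–Crafts annulation.
- **Cut:** C4–C4a and O1–C2.
- **Forward step:** a chiral Brønsted acid promotes ortho Friedel–Crafts 1,4-addition of 3-methoxyphenol A7 to dienone A8. Condensation of the phenol oxygen with the ketone then gives the 4H-chromene A6 with C4 set. Reduction of C2=C3 and desilylation would follow.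
- **In favour:** very convergent; A7 needs no prefunctionalisation; the benzyl group is at its final oxidation level. Chiral-acid-catalysed phenol/enone annulation to 4H-chromenes is a known reaction type, so enantiocontrol at C4 stands on firmer ground than in the chosen plan.
- **Against:** A7 has three nucleophilic positions, and 1,6-addition competes. The α-substituted dienone is a sluggish acceptor. A6 is a tetrasubstituted enol ether that must be reduced to the trans,trans chroman without touching the styryl alkene; this excludes catalytic hydrogenation and leaves an acidic ionic reduction that sets C2 and C3 by substrate control.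
- **Comparison:** this alternative is equal or better on precedent for C4, on redox economy and probably on step count. It is worse for C2 and C3, which the chosen plan sets together with C4 in one self-correcting step.

Key step: step 8

Remark: compound 5 is treated as a purchasable material.
Remark: the sense of induction in step 8 cannot be predicted with confidence; the ligand antipode that leads to (2R,3R,4R)-12 is to be selected, and the (S)-series is written.

## Route

Step 1
Reactants: 1 2-bromo-5-methoxyphenol; 2 2,4-dimethoxybenzyl alcohol
Product: 3 1-bromo-2-[(2,4-dimethoxybenzyl)oxy]-4-methoxybenzene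
Conditions: PPh3, DIAD, THF, 0 °C → rt
Reagents that add atoms: none
Why: Mitsunobu etherification: the primary benzylic alcohol is activated as its alkoxyphosphonium salt and displaced by the phenoxide, which gives the aryl benzyl ether in one step and avoids the unstable 2,4-dimethoxybenzyl chloride. No stereocenter is formed.

Step 2
Reactants: 3 1-bromo-2-[(2,4-dimethoxybenzyl)oxy]-4-methoxybenzene
Product: 4 2-{2-[(2,4-dimethoxybenzyl)oxy]-4-methoxyphenyl}-4,4,5,5-tetramethyl-1,3,2-dioxaborolane
Conditions: B2pin2, PdCl2(dppf) (3 mol %), KOAc, 1,4-dioxane, 90 °C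
Reagents that add atoms: bis(pinacolato)diboron, CC1(C)OB(OC1(C)C)B1OC(C)(C)C(C)(C)O1
Why: Miyaura borylation (oxidative addition of the aryl bromide to zerovalent palladium, acetate-assisted transmetalation, reductive elimination). KOAc is too weak to trigger Suzuki coupling of the product or to harm the benzyl ether, and the pinacol ester can be purified on silica.

Step 3
Reactants: 5 4-(tert-butyldimethylsilyloxy)benzaldehyde
Product: 6 (E)-tert-butyl[4-(2-iodoethenyl)phenoxy]dimethylsilane
Conditions: CHI3, CrCl2, THF, 0 °C → rt
Reagents that add atoms: iodoform, IC(I)I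
Why: Takai olefination: the geminal dichromium species formed from CHI3 and divalent chromium adds to the aldehyde and elimination gives the (E)-iodoalkene. The neutral conditions leave the aryl silyl ether intact.

Step 4
Reactants: 5 4-(tert-butyldimethylsilyloxy)benzaldehyde
Product: 7 rac-1-[4-(tert-butyldimethylsilyloxy)phenyl]prop-2-yn-1-ol
Conditions: HC≡CMgBr, THF, 0 °C; aq. NH4Cl
Reagents that add atoms: ethynylmagnesium bromide, C#C[Mg]Br
Why: Grignard 1,2-addition of an acetylide to an aromatic aldehyde. The new carbinol center is racemic and is removed by oxidation in step 6, so it needs no control.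

Step 5
Reactants: 6 (E)-tert-butyl[4-(2-iodoethenyl)phenoxy]dimethylsilane; 7 rac-1-[4-(tert-butyldimethylsilyloxy)phenyl]prop-2-yn-1-ol
Product: 8 rac-(E)-1,5-bis[4-(tert-butyldimethylsilyloxy)phenyl]pent-4-en-2-yn-1-ol
Conditions: PdCl2(PPh3)2 (2 mol %), CuI (4 mol %), Et3N, THF, rt
Reagents that add atoms: none
Why: Sonogashira coupling of an alkenyl iodide with a terminal alkyne at room temperature. Oxidative addition and reductive elimination proceed with retention, so the E geometry of 6 is carried into 8, and the free propargylic alcohol is tolerated.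

Step 6
Reactants: 8 rac-(E)-1,5-bis[4-(tert-butyldimethylsilyloxy)phenyl]pent-4-en-2-yn-1-ol
Product: 9 (E)-1,5-bis[4-(tert-butyldimethylsilyloxy)phenyl]pent-4-en-2-yn-1-one
Conditions: MnO2, CH2Cl2, rt
Reagents that add atoms: none
Why: MnO2 oxidises this alcohol selectively because it is both benzylic and propargylic. The heterogeneous, neutral conditions spare the silyl ethers and the enyne.

Step 7
Reactants: 9 (E)-1,5-bis[4-(tert-butyldimethylsilyloxy)phenyl]pent-4-en-2-yn-1-one; 4 2-{2-[(2,4-dimethoxybenzyl)oxy]-4-methoxyphenyl}-4,4,5,5-tetramethyl-1,3,2-dioxaborolane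
Product: 10 (2E,4E)-3-{2-[(2,4-dimethoxybenzyl)oxy]-4-methoxyphenyl}-1,5-bis[4-(tert-butyldimethylsilyloxy)phenyl]penta-2,4-dien-1-one
Conditions: [Rh(OH)(cod)]2 (3 mol %), 1,4-dioxane/H2O (10:1), 60 °C
Reagents that add atoms: none
Why: Rhodium-catalysed hydroarylation of an alkynone with an arylboron reagent: transmetalation gives an aryl–rhodium species, syn-carbometalation places ring A on the alkyne carbon remote from the carbonyl, and water protonates the alkenyl–rhodium bond with retention. Syn addition of aryl and H puts ring A trans to the aroyl group, which is the 2E geometry. The base-free hydroxo complex avoids cleavage of the aryl silyl ethers.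

Step 8
Reactants: 10 (2E,4E)-3-{2-[(2,4-dimethoxybenzyl)oxy]-4-methoxyphenyl}-1,5-bis[4-(tert-butyldimethylsilyloxy)phenyl]penta-2,4-dien-1-one
Product: 12 (2R,3R,4R)-2-(2,4-dimethoxyphenyl)-7-methoxy-3-[4-(tert-butyldimethylsilyloxy)benzoyl]-4-{(E)-2-[4-(tert-butyldimethylsilyloxy)phenyl]ethenyl}chroman (all-trans), via oxocarbenium enolate zwitterion 11 (not isolated)
Conditions: Sc(OTf)3 (10 mol %), C2-symmetric N,N'-dioxide ligand from (S)-pipecolic acid with 2,6-diisopropylanilide arms and a propane-1,3-diyl linker (12 mol %), 4 Å MS, ClCH2CH2Cl, 40 °C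
Reagents that add atoms: none
Why: Proposed new method: the Sc(OTf)3–N,N'-dioxide complex binds the ketone oxygen of 10 and activates the enone, so that one hydrogen of the OCH2 group shifts suprafacially as hydride through a six-membered transition state to the enone β-carbon (future C4), which the ortho substituent of the twisted ring A holds five atoms away; this gives the aryloxocarbenium/(Z)-enolate zwitterion 11. The enolate carbon (future C3) then adds to the oxocarbenium carbon (future C2) in a 6-(enolexo)-endo-trig aldol-type closure that forms the C2–C3 bond and the pyran ring. The closest known reaction type is the Lewis-acid-catalysed 1,5-hydride shift/cyclisation (internal redox) of benzylic ethers onto tethered alkylidene malonates and enones; new here are the β,β-disubstituted dienone acceptor and the creation of a stereocenter at the hydride-accepting carbon. C4 is set in the hydride transfer under catalyst control: the ligand sphere selects one of the two enantiomeric twist conformers about the ring A–C4 bond and thereby the enone face that receives hydride. C3 and C2 are set relative to C4 by the substrate: closure passes through a chair-like transition state with the styryl, aroyl and dimethoxyphenyl groups pseudo-equatorial, and because C3 is enolisable and the ring can reopen to 11, the all-equatorial all-trans isomer is the thermodynamic sink. The step needs 1,5-transfer to the β-carbon and C-alkylation of the enolate in preference to other paths; the substrate secures this because the donor C–H is activated by both oxygen and the electron-rich arene, only the β-carbon lies within reach of a six-membered transition state, and attack by the enolate oxygen would need an eight-membered ring. The single 2E geometry from step 7 means the catalyst meets one substrate isomer.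

Step 9
Reactants: 12 (2R,3R,4R)-2-(2,4-dimethoxyphenyl)-7-methoxy-3-[4-(tert-butyldimethylsilyloxy)benzoyl]-4-{(E)-2-[4-(tert-butyldimethylsilyloxy)phenyl]ethenyl}chroman
Product: 13 (2R,3S,4R)-2-(2,4-dimethoxyphenyl)-3-{hydroxy[4-(tert-butyldimethylsilyloxy)phenyl]methyl}-7-methoxy-4-{(E)-2-[4-(tert-butyldimethylsilyloxy)phenyl]ethenyl}chroman, mixture of carbinol epimers, ring substituents all-trans as in 12 (the C3 descriptor changes through the priority rules only)
Conditions: NaBH4, CeCl3·7H2O, MeOH/THF (1:1), −20 → 0 °C
Reagents that add atoms: none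
Why: Luche-type 1,2-reduction of the aryl ketone; the cerium salt speeds hydride addition and lowers the basicity of the medium, which guards against enolisation at C3 and β-elimination of O1. The carbinol forms as a mixture of epimers, which does not matter because this center is removed in step 11; C2, C3 and C4 are not touched.

Step 10
Reactants: 13 (2R,3S,4R)-2-(2,4-dimethoxyphenyl)-3-{hydroxy[4-(tert-butyldimethylsilyloxy)phenyl]methyl}-7-methoxy-4-{(E)-2-[4-(tert-butyldimethylsilyloxy)phenyl]ethenyl}chroman
Product: 14 (2R,3R,4R)-3-{acetoxy[4-(tert-butyldimethylsilyloxy)phenyl]methyl}-2-(2,4-dimethoxyphenyl)-7-methoxy-4-{(E)-2-[4-(tert-butyldimethylsilyloxy)phenyl]ethenyl}chroman, mixture of epimers at the acetoxy carbon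
Conditions: Ac2O, pyridine, DMAP (cat.), CH2Cl2, 0 °C → rt
Reagents that add atoms: acetic anhydride, CC(=O)OC(C)=O
Why: DMAP-catalysed acylation of a secondary alcohol under basic conditions. The acetate is the leaving group needed in step 11, and no cation is generated at the electron-rich benzylic position.

Step 11
Reactants: 14 (2R,3R,4R)-3-{acetoxy[4-(tert-butyldimethylsilyloxy)phenyl]methyl}-2-(2,4-dimethoxyphenyl)-7-methoxy-4-{(E)-2-[4-(tert-butyldimethylsilyloxy)phenyl]ethenyl}chroman
Product: 16 caraganin C [(2R,3R,4R)-2-(2,4-dimethoxyphenyl)-3-(4-hydroxybenzyl)-4-[(E)-2-(4-hydroxyphenyl)ethenyl]-7-methoxychroman], via para-quinone methide 15 (not isolated)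
Conditions: NaBH4, TBAF (1 M in THF), DMF, 0 °C → rt; aq. NH4Cl
Reagents that add atoms: none
Why: Fluoride cleaves both aryl silyl ethers; the phenoxide para to the acetoxy-bearing carbon expels acetate by 1,6-elimination to give para-quinone methide 15, and borohydride adds to its exocyclic carbon, restoring the phenol and leaving CH2. Both events are known reaction types (fluoride-triggered quinone methide release from 4-silyloxybenzyl esters; hydride reduction of quinone methides). The medium stays basic, so the C2–O1 bond, the styryl alkene and the three ring stereocenters are not at risk.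

## Compound list

1 | 2-bromo-5-methoxyphenol | COc1ccc(Br)c(O)c1 | starting material
2 | 2,4-dimethoxybenzyl alcohol | COc1ccc(CO)c(OC)c1 | starting material
3 | 1-bromo-2-[(2,4-dimethoxybenzyl)oxy]-4-methoxybenzene | COc1ccc(Br)c(OCc2ccc(OC)cc2OC)c1 | intermediate
4 | 2-{2-[(2,4-dimethoxybenzyl)oxy]-4-methoxyphenyl}-4,4,5,5-tetramethyl-1,3,2-dioxaborolane | COc1ccc(B2OC(C)(C)C(C)(C)O2)c(OCc2ccc(OC)cc2OC)c1 | intermediate
5 | 4-(tert-butyldimethylsilyloxy)benzaldehyde | CC(C)(C)[Si](C)(C)Oc1ccc(C=O)cc1 | starting material
6 | (E)-tert-butyl[4-(2-iodoethenyl)phenoxy]dimethylsilane | CC(C)(C)[Si](C)(C)Oc1ccc(/C=C/I)cc1 | intermediate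
7 | rac-1-[4-(tert-butyldimethylsilyloxy)phenyl]prop-2-yn-1-ol | CC(C)(C)[Si](C)(C)Oc1ccc(C(O)C#C)cc1 | intermediate
8 | rac-(E)-1,5-bis[4-(tert-butyldimethylsilyloxy)phenyl]pent-4-en-2-yn-1-ol | CC(C)(C)[Si](C)(C)Oc1ccc(/C=C/C#CC(O)c2ccc(O[Si](C)(C)C(C)(C)C)cc2)cc1 | intermediate
9 | (E)-1,5-bis[4-(tert-butyldimethylsilyloxy)phenyl]pent-4-en-2-yn-1-one | CC(C)(C)[Si](C)(C)Oc1ccc(/C=C/C#CC(=O)c2ccc(O[Si](C)(C)C(C)(C)C)cc2)cc1 | intermediate
10 | (2E,4E)-3-{2-[(2,4-dimethoxybenzyl)oxy]-4-methoxyphenyl}-1,5-bis[4-(tert-butyldimethylsilyloxy)phenyl]penta-2,4-dien-1-one | COc1ccc(c(c1)OCc1ccc(OC)cc1OC)/C(/C=C/c1ccc(O[Si](C)(C)C(C)(C)C)cc1)=C/C(=O)c1ccc(O[Si](C)(C)C(C)(C)C)cc1 | intermediate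
11 | aryloxocarbenium/(Z)-enolate zwitterion formed by 1,5-hydride shift (catalyst-bound, C4 already R-configured as in 12) | COc1ccc([C@H](/C=C/c2ccc(O[Si](C)(C)C(C)(C)C)cc2)/C=C(\[O-])c2ccc(O[Si](C)(C)C(C)(C)C)cc2)c([O+]=Cc2ccc(OC)cc2OC)c1 | intermediate (not isolated)
12 | (2R,3R,4R)-2-(2,4-dimethoxyphenyl)-7-methoxy-3-[4-(tert-butyldimethylsilyloxy)benzoyl]-4-{(E)-2-[4-(tert-butyldimethylsilyloxy)phenyl]ethenyl}chroman | COc1ccc2c(c1)O[C@@H](c1ccc(OC)cc1OC)[C@H](C(=O)c1ccc(O[Si](C)(C)C(C)(C)C)cc1)[C@H]2/C=C/c1ccc(O[Si](C)(C)C(C)(C)C)cc1 | intermediate
13 | (2R,3S,4R)-2-(2,4-dimethoxyphenyl)-3-{hydroxy[4-(tert-butyldimethylsilyloxy)phenyl]methyl}-7-methoxy-4-{(E)-2-[4-(tert-butyldimethylsilyloxy)phenyl]ethenyl}chroman, carbinol epimers | COc1ccc2c(c1)O[C@@H](c1ccc(OC)cc1OC)[C@H](C(O)c1ccc(O[Si](C)(C)C(C)(C)C)cc1)[C@H]2/C=C/c1ccc(O[Si](C)(C)C(C)(C)C)cc1 | intermediate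
14 | (2R,3R,4R)-3-{acetoxy[4-(tert-butyldimethylsilyloxy)phenyl]methyl}-2-(2,4-dimethoxyphenyl)-7-methoxy-4-{(E)-2-[4-(tert-butyldimethylsilyloxy)phenyl]ethenyl}chroman, epimers at the acetoxy carbon | COc1ccc2c(c1)O[C@@H](c1ccc(OC)cc1OC)[C@H](C(OC(C)=O)c1ccc(O[Si](C)(C)C(C)(C)C)cc1)[C@H]2/C=C/c1ccc(O[Si](C)(C)C(C)(C)C)cc1 | intermediate
15 | 4-{[(2R,3R,4R)-2-(2,4-dimethoxyphenyl)-4-[(E)-2-(4-hydroxyphenyl)ethenyl]-7-methoxychroman-3-yl]methylidene}cyclohexa-2,5-dien-1-one | COc1ccc2c(c1)O[C@@H](c1ccc(OC)cc1OC)[C@H](C=C1C=CC(=O)C=C1)[C@H]2/C=C/c1ccc(O)cc1 | intermediate (not isolated)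
16 | caraganin C, (2R,3R,4R)-2-(2,4-dimethoxyphenyl)-3-(4-hydroxybenzyl)-4-[(E)-2-(4-hydroxyphenyl)ethenyl]-7-methoxychroman | COc1ccc2c(c1)O[C@@H](c1ccc(OC)cc1OC)[C@H](Cc1ccc(O)cc1)[C@H]2/C=C/c1ccc(O)cc1 | target

## Step count and least certain steps

Total step count: 11. Longest linear sequence: 8 steps (steps 3, 5, 6, 7, 8, 9, 10 and 11, from 5 to 16).

**Step 8 (key step, proposed new method).**
- Most likely failure: poor facial selectivity in the hydride transfer, because a monodentate ketone gives a loosely organised chiral environment and the Lewis-acid-bound dienone can rotate about its central double bond.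
- Also possible: ionisation of the benzyl ether C–O bond by the Lewis acid, and electrocyclisation of the cis-dienone unit to a 2H-pyran followed by hydride loss to a pyrylium ion.
- The electron-rich, β,β-disubstituted acceptor may also take up hydride slowly.
- Fallback with known chemistry, setting out from 5 and returning at 12:
  - Boron–Wittig olefination of 5 with bis[(pinacolato)boryl]methane and LiTMP should give (E)-tert-butyldimethyl{4-[2-(4,4,5,5-tetramethyl-1,3,2-dioxaborolan-2-yl)ethenyl]phenoxy}silane F1.
  - Asymmetric conjugate addition of F1 to 7-methoxycoumarin, catalysed by Rh(acac)(C2H4)2 with a SEGPHOS-type bisphosphine of the appropriate hand, should give (S)-7-methoxy-4-{(E)-2-[4-(tert-butyldimethylsilyloxy)phenyl]ethenyl}chroman-2-one F2. This fixes C4.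
  - Lactone opening with N,O-dimethylhydroxylamine hydrochloride and i-PrMgCl should give the Weinreb amide (S,E)-3-(2-hydroxy-4-methoxyphenyl)-N-methoxy-N-methyl-5-[4-(tert-butyldimethylsilyloxy)phenyl]pent-4-enamide F3.
  - Excess 4-(tert-butyldimethylsilyloxy)phenylmagnesium bromide should give the keto phenol (S,E)-3-(2-hydroxy-4-methoxyphenyl)-1,5-bis[4-(tert-butyldimethylsilyloxy)phenyl]pent-4-en-1-one F4.
  - Pyrrolidine-mediated aldol condensation of F4 with 2,4-dimethoxybenzaldehyde, followed by oxa-Michael ring closure of the resulting enone, should give 12 under thermodynamic control.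

**Step 7.**
- Most likely failure: protodeboronation of the electron-rich, ortho-alkoxy boronate outruns transmetalation and insertion, or the alkenyl–rhodium intermediate isomerises and erodes the 2E geometry.
- Fallback, setting out from 3 and 9 and returning at 10: formate-mediated palladium-catalysed hydroarylation (reductive Heck reaction) of 9 with bromide 3 [Pd(OAc)2, P(o-tol)3, HCO2K, DMF, 60 °C]. Aryl–palladium adds syn across the alkyne with the aryl group on the carbon remote from the carbonyl, and formate-derived hydride cleaves the alkenyl–palladium bond. The boron reagent and step 2 are bypassed; no new compound is made.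

**Step 11.**
- Most likely failure: tautomerisation of the quinone methide by loss of the C3 hydrogen before hydride arrives, or cleavage of the acetate before the elimination.
- Fallback, setting out from 13 and returning at 16: ionic deoxygenation of 13 with Et3SiH and BF3·OEt2 in CH2Cl2 at −78 °C should give (2R,3R,4R)-2-(2,4-dimethoxyphenyl)-7-methoxy-3-[4-(tert-butyldimethylsilyloxy)benzyl]-4-{(E)-2-[4-(tert-butyldimethylsilyloxy)phenyl]ethenyl}chroman F5, and TBAF buffered with AcOH should then give 16. This is a cationic route instead of the quinone-methide route; the low temperature is meant to keep the C2–O1 bond from ionising.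

**Step 3.**
- Most likely failure: erosion of E-selectivity or incomplete conversion with the electron-rich aldehyde.
- Fallback, setting out from 5 and returning at 8 (steps 3 to 5 replaced by a Corey–Fuchs sequence):
  - Wittig reaction of 5 with Ph3P=CHCHO should give (E)-3-[4-(tert-butyldimethylsilyloxy)phenyl]prop-2-enal F6.
  - CBr4/PPh3 should give tert-butyl{4-[(1E)-4,4-dibromobuta-1,3-dien-1-yl]phenoxy}dimethylsilane F7.
  - n-BuLi (2 equiv, THF, −78 °C) should give lithium (E)-4-[4-(tert-butyldimethylsilyloxy)phenyl]but-3-en-1-yn-1-ide F8, which is not isolated and adds to a second portion of 5 to give 8.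

## Further compounds

F1 | step 8 | (E)-tert-butyldimethyl{4-[2-(4,4,5,5-tetramethyl-1,3,2-dioxaborolan-2-yl)ethenyl]phenoxy}silane | CC(C)(C)[Si](C)(C)Oc1ccc(/C=C/B2OC(C)(C)C(C)(C)O2)cc1
F2 | step 8 | (S)-7-methoxy-4-{(E)-2-[4-(tert-butyldimethylsilyloxy)phenyl]ethenyl}chroman-2-one | COc1ccc2c(c1)OC(=O)C[C@H]2/C=C/c1ccc(O[Si](C)(C)C(C)(C)C)cc1
F3 | step 8 | (S,E)-3-(2-hydroxy-4-methoxyphenyl)-N-methoxy-N-methyl-5-[4-(tert-butyldimethylsilyloxy)phenyl]pent-4-enamide | COc1ccc(c(O)c1)[C@@H](CC(=O)N(C)OC)/C=C/c1ccc(O[Si](C)(C)C(C)(C)C)cc1
F4 | step 8 | (S,E)-3-(2-hydroxy-4-methoxyphenyl)-1,5-bis[4-(tert-butyldimethylsilyloxy)phenyl]pent-4-en-1-one | COc1ccc(c(O)c1)[C@@H](CC(=O)c1ccc(O[Si](C)(C)C(C)(C)C)cc1)/C=C/c1ccc(O[Si](C)(C)C(C)(C)C)cc1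
F0 | step 7 | none | none
F5 | step 11 | (2R,3R,4R)-2-(2,4-dimethoxyphenyl)-7-methoxy-3-[4-(tert-butyldimethylsilyloxy)benzyl]-4-{(E)-2-[4-(tert-butyldimethylsilyloxy)phenyl]ethenyl}chroman | COc1ccc2c(c1)O[C@@H](c1ccc(OC)cc1OC)[C@H](Cc1ccc(O[Si](C)(C)C(C)(C)C)cc1)[C@H]2/C=C/c1ccc(O[Si](C)(C)C(C)(C)C)cc1
F6 | step 3 | (E)-3-[4-(tert-butyldimethylsilyloxy)phenyl]prop-2-enal | CC(C)(C)[Si](C)(C)Oc1ccc(/C=C/C=O)cc1
F7 | step 3 | tert-butyl{4-[(1E)-4,4-dibromobuta-1,3-dien-1-yl]phenoxy}dimethylsilane | CC(C)(C)[Si](C)(C)Oc1ccc(/C=C/C=C(Br)Br)cc1
F8 | step 3 | lithium (E)-4-[4-(tert-butyldimethylsilyloxy)phenyl]but-3-en-1-yn-1-ide | [Li]C#C/C=C/c1ccc(O[Si](C)(C)C(C)(C)C)cc1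
A1 | alternative 1 | caraganin C diacetate | COc1ccc2c(c1)O[C@@H](c1ccc(OC)cc1OC)[C@H](Cc1ccc(OC(C)=O)cc1)[C@H]2/C=C/c1ccc(OC(C)=O)cc1
A2 | alternative 1 | 2,4-dimethoxybenzaldehyde bis(3-methoxyphenyl) acetal | COc1cccc(OC(Oc2cccc(OC)c2)c2ccc(OC)cc2OC)c1
A3 | alternative 1 | (1E,3E)-1,5-bis(4-acetoxyphenyl)penta-1,3-diene | CC(=O)Oc1ccc(C/C=C/C=C/c2ccc(OC(C)=O)cc2)cc1
A4 | alternative 2 | trans-3-(4-hydroxybenzyl)-4-[(E)-4-hydroxystyryl]-7-methoxy-3,4-dihydrocoumarin | COc1ccc2c(c1)OC(=O)[C@H](Cc1ccc(O)cc1)[C@H]2/C=C/c1ccc(O)cc1
A5 | alternative 2 | trans-2-(4-hydroxybenzyl)-3-[(E)-4-hydroxystyryl]-6-methoxyindan-1-one | COc1ccc2c(c1)C(=O)[C@H](Cc1ccc(O)cc1)[C@H]2/C=C/c1ccc(O)cc1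
A6 | alternative 3 | 2-(2,4-dimethoxyphenyl)-7-methoxy-3-[4-(tert-butyldimethylsilyloxy)benzyl]-4-{(E)-2-[4-(tert-butyldimethylsilyloxy)phenyl]ethenyl}-4H-chromene | COc1ccc2c(c1)OC(c1ccc(OC)cc1OC)=C(Cc1ccc(O[Si](C)(C)C(C)(C)C)cc1)[C@H]2/C=C/c1ccc(O[Si](C)(C)C(C)(C)C)cc1
A7 | alternative 3 | 3-methoxyphenol | COc1cccc(O)c1
A8 | alternative 3 | (2E,4E)-1-(2,4-dimethoxyphenyl)-2-[4-(tert-butyldimethylsilyloxy)benzyl]-5-[4-(tert-butyldimethylsilyloxy)phenyl]penta-2,4-dien-1-one | COc1ccc(C(=O)/C(Cc2ccc(O[Si](C)(C)C(C)(C)C)cc2)=C/C=C/c2ccc(O[Si](C)(C)C(C)(C)C)cc2)c(OC)c1
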